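**Retrosynthetic overview**
1. Target 15 comes from allyl ether 14 by Pd deallylation; 14 comes from the 5-O-prenyl dihydroflavonol 11 by a europium-catalysed Claisen–Cope shift of the prenyl group from O5 to C8.
2. 11 comes from dialdehyde 10: the C3–C4 bond is made by a chiral-carbene intramolecular benzoin (acyl anion equivalent at C4 adds to the C3 aldehyde), which closes ring C and sets C2 and C3 in one dynamic kinetic step.
3. 10 comes from aryl ether 8 by reduction/oxidation; 8 comes from phenol 3 and racemic α-bromo ester 7 (Williamson).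
4. 3 comes from 2,4,6-trihydroxybenzaldehyde 1 (4-O-methylation, then mono-O-prenylation of two equivalent OH groups); 7 comes from homoisovanillic acid 4.
5. Ring order: rings A and B are bought; ring C is the only ring formed (step 8).

Whichever antipode of the aminoindanol-derived triazolium salt delivers the (3R) carbinol is taken; both are commercial.

Abbreviations: allyl = prop-2-en-1-yl; prenyl = 3-methylbut-2-en-1-yl.

**Step 1**
Reactants: 1 2,4,6-trihydroxybenzaldehyde
Product: 2 2,6-dihydroxy-4-methoxybenzaldehyde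
Conditions: Me2SO4 (1.0 equiv), K2CO3 (1.0 equiv), acetone, rt
Reagents that add atoms: dimethyl sulfate, COS(=O)(=O)OC
Why: Williamson O-methylation; the 4-OH is the only hydroxyl not hydrogen-bonded to the formyl group and is the most acidic, so one equivalent of base and electrophile alkylates it selectively.

**Step 2**
Reactants: 2 2,6-dihydroxy-4-methoxybenzaldehyde
Product: 3 2-hydroxy-4-methoxy-6-[(3-methylbut-2-en-1-yl)oxy]benzaldehyde
Conditions: prenyl bromide (1.05 equiv), K2CO3 (1.1 equiv), acetone, 50 °C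
Reagents that add atoms: prenyl bromide (1-bromo-3-methylbut-2-ene), CC(C)=CCBr
Why: Williamson mono-O-prenylation of one of two equivalent chelated hydroxyls; the remaining OH of 3 is more tightly chelated and less acidic, so the reaction stops at the mono-ether.

**Step 3**
Reactants: 4 2-(3-hydroxy-4-methoxyphenyl)acetic acid (homoisovanillic acid)
Product: 5 allyl 2-[3-(allyloxy)-4-methoxyphenyl]acetate
Conditions: allyl bromide (2.4 equiv), K2CO3 (2.5 equiv), DMF, rt to 50 °C
Reagents that add atoms: allyl bromide, C=CCBr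
Why: one-pot carboxylate and phenoxide alkylation (Williamson type) protects the phenol as an allyl ether and gives an ester ready for enolisation.

**Step 4**
Reactants: 5 allyl 2-[3-(allyloxy)-4-methoxyphenyl]acetate
Product: 7 rac-allyl 2-[3-(allyloxy)-4-methoxyphenyl]-2-bromoacetate, via lithium enolate 6 (not isolated)
Conditions: LiN(SiMe3)2, THF, −78 °C; cannulated into NBS, THF, −78 °C; AcOH quench; used crude
Reagents that add atoms: N-bromosuccinimide, O=C1CCC(=O)N1Br
Why: electrophilic α-bromination of a preformed ester enolate (inverse addition suppresses dibromination); the new stereocentre is deliberately left racemic because it is made dynamic and resolved in step 8.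

**Step 5**
Reactants: 3 2-hydroxy-4-methoxy-6-[(3-methylbut-2-en-1-yl)oxy]benzaldehyde; 7 rac-allyl 2-[3-(allyloxy)-4-methoxyphenyl]-2-bromoacetate
Product: 8 rac-allyl 2-[3-(allyloxy)-4-methoxyphenyl]-2-{2-formyl-5-methoxy-3-[(3-methylbut-2-en-1-yl)oxy]phenoxy}acetate
Conditions: K2CO3 (1.5 equiv), DMF, 0 °C to rt
Reagents that add atoms: none
Why: SN2 Williamson etherification of the chelated phenoxide of 3 by the activated secondary benzylic α-bromo ester at room temperature, mild enough to avoid aldol closure of the ester α-carbon onto the formyl group.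

**Step 6**
Reactants: 8 rac-allyl 2-[3-(allyloxy)-4-methoxyphenyl]-2-{2-formyl-5-methoxy-3-[(3-methylbut-2-en-1-yl)oxy]phenoxy}acetate
Product: 9 rac-2-[3-(allyloxy)-4-methoxyphenyl]-2-{2-(hydroxymethyl)-5-methoxy-3-[(3-methylbut-2-en-1-yl)oxy]phenoxy}ethan-1-ol
Conditions: LiAlH4, THF, 0 °C; Fieser work-up (H2O, aq. NaOH); used crude
Reagents that add atoms: none
Why: LiAlH4 hydride reduction takes both the aryl aldehyde and the ester to primary alcohols without touching aryl ethers or alkenes, so both carbons can be brought to the aldehyde level together in the next step.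

**Step 7**
Reactants: 9 rac-2-[3-(allyloxy)-4-methoxyphenyl]-2-{2-(hydroxymethyl)-5-methoxy-3-[(3-methylbut-2-en-1-yl)oxy]phenoxy}ethan-1-ol
Product: 10 rac-2-{1-[3-(allyloxy)-4-methoxyphenyl]-2-oxoethoxy}-4-methoxy-6-[(3-methylbut-2-en-1-yl)oxy]benzaldehyde
Conditions: Dess–Martin periodinane (2.4 equiv), NaHCO3 (excess), CH2Cl2, 0 °C to rt; filtered and used crude
Reagents that add atoms: none
Why: Dess–Martin oxidation of both primary alcohols under NaHCO3 buffering (the trioxygenated benzylic alcohol is acid-labile) gives the dialdehyde, whose C2–H is acidic enough that it is simply carried on as the racemate.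

**Step 8**
Reactants: 10 rac-2-{1-[3-(allyloxy)-4-methoxyphenyl]-2-oxoethoxy}-4-methoxy-6-[(3-methylbut-2-en-1-yl)oxy]benzaldehyde
Product: 11 (2R,3R)-2-[3-(allyloxy)-4-methoxyphenyl]-3-hydroxy-7-methoxy-5-[(3-methylbut-2-en-1-yl)oxy]-2,3-dihydro-4H-chromen-4-one
Conditions: cis-2-phenyl-5a,10b-dihydro-4H,6H-indeno[2,1-b][1,2,4]triazolo[4,3-d][1,4]oxazin-2-ium tetrafluoroborate (15 mol %, the enantiomer that gives (2R,3R)-11), iPr2NEt (1.0 equiv), toluene, 4 Å MS, rt
Reagents that add atoms: none
Why: Proposed new method: intramolecular aldehyde–aldehyde crossed benzoin with dynamic kinetic resolution, the closest known types being the chiral-triazolium aldehyde–ketone benzoin cyclisation of 2-(2-oxoalkoxy)benzaldehydes to 3-hydroxychroman-4-ones and dynamic kinetic cross-benzoin additions to racemising α-stereogenic carbonyl acceptors; the carbene adds to the aryl aldehyde to give the Breslow intermediate (acyl anion equivalent at C4), which attacks the α,α-disubstituted C3 aldehyde (a hindered acyl donor, hence the acceptor) in a 6-exo closure whose face is chosen by the catalyst (3R), while the C2–H (α-formyl, benzylic, α-aryloxy) racemises through the enol under iPr2NEt so that both enantiomers of 10 funnel through the matched chair-like transition state with aryl and OH equatorial, giving the 2,3-trans (2R,3R) ketol, in which C2 is no longer epimerisable.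

**Step 9**
Reactants: 11 (2R,3R)-2-[3-(allyloxy)-4-methoxyphenyl]-3-hydroxy-7-methoxy-5-[(3-methylbut-2-en-1-yl)oxy]-2,3-dihydro-4H-chromen-4-one
Product: 14 (2R,3R)-2-[3-(allyloxy)-4-methoxyphenyl]-3,5-dihydroxy-7-methoxy-8-(3-methylbut-2-en-1-yl)-2,3-dihydro-4H-chromen-4-one, via ortho-Claisen dienone 12 (not isolated), via para-Cope dienone 13 (not isolated)
Conditions: Eu(fod)3 [Eu(C10H10F7O2)3] (10 mol %), NaHCO3, PhCl, 85 °C
Reagents that add atoms: none
Why: europium-catalysed aromatic Claisen rearrangement (chelation by O5 and the C4 carbonyl) to C6, then Cope rearrangement to C8 and enolisation, the para-Claisen–Cope sequence known for 5-O-prenyl flavonoids; it frees the 5-OH, places the prenyl group at C8 and touches neither stereocentre.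

**Step 10**
Reactants: 14 (2R,3R)-2-[3-(allyloxy)-4-methoxyphenyl]-3,5-dihydroxy-7-methoxy-8-(3-methylbut-2-en-1-yl)-2,3-dihydro-4H-chromen-4-one
Product: 15 (2R,3R)-3,5-dihydroxy-2-(3-hydroxy-4-methoxyphenyl)-7-methoxy-8-(3-methylbut-2-en-1-yl)-2,3-dihydro-4H-chromen-4-one
Conditions: Pd(PPh3)4 (5 mol %), morpholine (5 equiv), THF, rt
Reagents that add atoms: none
Why: Tsuji–Trost deallylation; zerovalent palladium ionises the aryl allyl ether and morpholine traps the π-allyl fragment, leaving the C-prenyl group, the ketol and both stereocentres untouched.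

**Compound list**
1 | 2,4,6-trihydroxybenzaldehyde | O=Cc1c(O)cc(O)cc1O | starting material
2 | 2,6-dihydroxy-4-methoxybenzaldehyde | COc1cc(O)c(C=O)c(O)c1 | intermediate
3 | 2-hydroxy-4-methoxy-6-[(3-methylbut-2-en-1-yl)oxy]benzaldehyde | COc1cc(O)c(C=O)c(OCC=C(C)C)c1 | intermediate
4 | 2-(3-hydroxy-4-methoxyphenyl)acetic acid | COc1ccc(CC(=O)O)cc1O | starting material
5 | allyl 2-[3-(allyloxy)-4-methoxyphenyl]acetate | COc1ccc(CC(=O)OCC=C)cc1OCC=C | intermediate
6 | lithium enolate of 5 (not isolated) | COc1ccc(C=C([O-])OCC=C)cc1OCC=C.[Li+] | intermediate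
7 | rac-allyl 2-[3-(allyloxy)-4-methoxyphenyl]-2-bromoacetate | COc1ccc(C(Br)C(=O)OCC=C)cc1OCC=C | intermediate
8 | rac-allyl 2-[3-(allyloxy)-4-methoxyphenyl]-2-{2-formyl-5-methoxy-3-[(3-methylbut-2-en-1-yl)oxy]phenoxy}acetate | COc1ccc(C(Oc2cc(OC)cc(OCC=C(C)C)c2C=O)C(=O)OCC=C)cc1OCC=C | intermediate
9 | rac-2-[3-(allyloxy)-4-methoxyphenyl]-2-{2-(hydroxymethyl)-5-methoxy-3-[(3-methylbut-2-en-1-yl)oxy]phenoxy}ethan-1-ol | COc1ccc(C(CO)Oc2cc(OC)cc(OCC=C(C)C)c2CO)cc1OCC=C | intermediate
10 | rac-2-{1-[3-(allyloxy)-4-methoxyphenyl]-2-oxoethoxy}-4-methoxy-6-[(3-methylbut-2-en-1-yl)oxy]benzaldehyde | COc1ccc(C(C=O)Oc2cc(OC)cc(OCC=C(C)C)c2C=O)cc1OCC=C | intermediate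
11 | (2R,3R)-2-[3-(allyloxy)-4-methoxyphenyl]-3-hydroxy-7-methoxy-5-[(3-methylbut-2-en-1-yl)oxy]-2,3-dihydro-4H-chromen-4-one | COc1ccc([C@H]2Oc3cc(OC)cc(OCC=C(C)C)c3C(=O)[C@@H]2O)cc1OCC=C | intermediate
12 | (2R,3R)-2-[3-(allyloxy)-4-methoxyphenyl]-3-hydroxy-7-methoxy-6-(2-methylbut-3-en-2-yl)-2,3-dihydro-4H-chromene-4,5(6H)-dione, C6 epimers (not isolated) | COc1ccc([C@H]2OC3=C(C(=O)C(C(C)(C)C=C)C(OC)=C3)C(=O)[C@@H]2O)cc1OCC=C | intermediate
13 | (2R,3R)-2-[3-(allyloxy)-4-methoxyphenyl]-3-hydroxy-7-methoxy-8-(3-methylbut-2-en-1-yl)-2,3-dihydro-4H-chromene-4,5(8H)-dione, C8 epimers (not isolated) | COc1ccc([C@H]2OC3=C(C(=O)C=C(OC)C3CC=C(C)C)C(=O)[C@@H]2O)cc1OCC=C | intermediate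
14 | (2R,3R)-2-[3-(allyloxy)-4-methoxyphenyl]-3,5-dihydroxy-7-methoxy-8-(3-methylbut-2-en-1-yl)-2,3-dihydro-4H-chromen-4-one | COc1ccc([C@H]2Oc3c(CC=C(C)C)c(OC)cc(O)c3C(=O)[C@@H]2O)cc1OCC=C | intermediate
15 | (2R,3R)-3,5-dihydroxy-2-(3-hydroxy-4-methoxyphenyl)-7-methoxy-8-(3-methylbut-2-en-1-yl)-2,3-dihydro-4H-chromen-4-one | COc1ccc([C@H]2Oc3c(CC=C(C)C)c(OC)cc(O)c3C(=O)[C@@H]2O)cc1O | target

**Totals**
Total step count: 10. Longest linear sequence: 8 steps (from 1 through steps 1, 2, 5–10; the branch from 4 through steps 3, 4, 5–10 is equally long).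

**Three steps most likely to fail**

Step 8 (carbene benzoin). This is the least certain step. The carbene may engage the C3 aldehyde instead; a Breslow intermediate there can expel the aryloxide (ending as an aryl ester or 3-arylcoumarin) or give the regioisomeric ketol. The 2,6-dioxygenated aryl aldehyde is a slow acyl donor, the enolisable aldehyde can undergo aldol closure, and the dynamic resolution may give only modest ee. The fallback closes ring C through the O1–C2 bond and keeps the acyl anion chemistry as a simple hydroxymethylation. It sets out from 3. A thiazolium-carbene crossed benzoin of 3 with paraformaldehyde (3-benzyl-5-(2-hydroxyethyl)-4-methylthiazolium chloride, iPr2NEt, THF, 60 °C) gives 2-hydroxy-1-{2-hydroxy-4-methoxy-6-[(3-methylbut-2-en-1-yl)oxy]phenyl}ethan-1-one F1. Commercial isovanillin is O-allylated (allyl bromide, K2CO3, DMF) to 3-(allyloxy)-4-methoxybenzaldehyde F2. A direct syn-selective asymmetric aldol of F1 with F2 (dinuclear zinc–ProPhenol catalyst from ZnEt2, THF, 4 Å MS, −20 °C, ligand antipode chosen for the syn (2R,3S) diol) gives (2R,3S)-3-[3-(allyloxy)-4-methoxyphenyl]-2,3-dihydroxy-1-{2-hydroxy-4-methoxy-6-[(3-methylbut-2-en-1-yl)oxy]phenyl}propan-1-one F3. Mitsunobu cyclisation (PPh3, DIAD, THF, 0 °C) of the phenol onto the benzylic carbinol with inversion comes back to the route at 11.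

Step 9 (Claisen–Cope). The sequence may stop at the 6-(1,1-dimethylallyl) phenol (Claisen without Cope), lose the prenyl group, or turn over slowly because the 3-OH/C4 carbonyl also binds europium. The fallback moves the sigmatropic shift to the open-chain stage, where only the formyl group chelates. It sets out from 8. The same europium catalyst (or heating in N,N-diethylaniline at 190 °C) gives rac-allyl 2-[2-formyl-3-hydroxy-5-methoxy-6-(3-methylbut-2-en-1-yl)phenoxy]-2-[3-(allyloxy)-4-methoxyphenyl]acetate F4. LiAlH4 gives rac-2-[3-hydroxy-2-(hydroxymethyl)-5-methoxy-6-(3-methylbut-2-en-1-yl)phenoxy]-2-[3-(allyloxy)-4-methoxyphenyl]ethan-1-ol F5. Parikh–Doering oxidation (SO3·pyridine, DMSO, iPr2NEt) gives rac-6-hydroxy-4-methoxy-2-{1-[3-(allyloxy)-4-methoxyphenyl]-2-oxoethoxy}-3-(3-methylbut-2-en-1-yl)benzaldehyde F6. The triazolium-catalysed benzoin of step 8 applied to F6 then closes ring C and comes back to the route at 14.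

Step 5 (etherification). The p-alkoxybenzylic bromide 7 may solvolyse or eliminate, and under base the product can close by aldol addition of the ester α-carbon onto the formyl group (a dihydrobenzofuranol). The fallback forms the C–O bond by redox condensation under neutral conditions. It sets out from 5. Enolate 6 is hydroxylated with 2-(phenylsulfonyl)-3-phenyloxaziridine to rac-allyl 2-[3-(allyloxy)-4-methoxyphenyl]-2-hydroxyacetate F7. Mitsunobu etherification of F7 with phenol 3 (PPh3, DIAD, THF, 0 °C to rt) comes back to the route at 8.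

**Further compounds**
F1 | step 8 | 2-hydroxy-1-{2-hydroxy-4-methoxy-6-[(3-methylbut-2-en-1-yl)oxy]phenyl}ethan-1-one | COc1cc(O)c(C(=O)CO)c(OCC=C(C)C)c1
F2 | step 8 | 3-(allyloxy)-4-methoxybenzaldehyde | COc1ccc(C=O)cc1OCC=C
F3 | step 8 | (2R,3S)-3-[3-(allyloxy)-4-methoxyphenyl]-2,3-dihydroxy-1-{2-hydroxy-4-methoxy-6-[(3-methylbut-2-en-1-yl)oxy]phenyl}propan-1-one | COc1ccc([C@H](O)[C@@H](O)C(=O)c2c(O)cc(OC)cc2OCC=C(C)C)cc1OCC=C
F4 | step 9 | rac-allyl 2-[2-formyl-3-hydroxy-5-methoxy-6-(3-methylbut-2-en-1-yl)phenoxy]-2-[3-(allyloxy)-4-methoxyphenyl]acetate | COc1ccc(C(Oc2c(CC=C(C)C)c(OC)cc(O)c2C=O)C(=O)OCC=C)cc1OCC=C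
F5 | step 9 | rac-2-[3-hydroxy-2-(hydroxymethyl)-5-methoxy-6-(3-methylbut-2-en-1-yl)phenoxy]-2-[3-(allyloxy)-4-methoxyphenyl]ethan-1-ol | COc1ccc(C(CO)Oc2c(CC=C(C)C)c(OC)cc(O)c2CO)cc1OCC=C
F6 | step 9 | rac-6-hydroxy-4-methoxy-2-{1-[3-(allyloxy)-4-methoxyphenyl]-2-oxoethoxy}-3-(3-methylbut-2-en-1-yl)benzaldehyde | COc1ccc(C(C=O)Oc2c(CC=C(C)C)c(OC)cc(O)c2C=O)cc1OCC=C
F7 | step 5 | rac-allyl 2-[3-(allyloxy)-4-methoxyphenyl]-2-hydroxyacetate | COc1ccc(C(O)C(=O)OCC=C)cc1OCC=C
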